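**Remarks on the chemistry (assumptions)**

- Hydrindanes carry the indane locants (ring B: C1, C2, C3, C3a, C7a; ring A: C3a, C4–C7, C7a); β is the face of H-7a. Decalins 9–11 carry naphthalen-2(1H)-one locants, which map onto the hydrindane as C2→C2, C3→acetyl carbon, C4→C1, C4a→C7a, C5→C7, C6→C6, C7→C5, C8→C4, C8a→C3a, C1→C3.
- 12 is written as one enol tautomer; it equilibrates with its diketo forms, so C1 has no fixed configuration before step 9.
- Alkaline epoxidation of 10 is expected on the α face (axial attack trans to H-4a), so 11 is drawn as the α-epoxide; the β-epoxide would converge on the same 12.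

## Structural features

The target is a trans-fused hydrindane (oplopane skeleton): six-membered ring A (C3a, C4, C5, C6, C7, C7a) and five-membered ring B (C1, C2, C3, C3a, C7a) share the C3a–C7a bond, with H-3a and H-7a anti. Ring A carries an exocyclic methylene at C4, an axial (2S,3S)-2,3-epoxy-2-methylbutanoate at C6 and, cis to it, an equatorial isopropyl group at C7. Ring B carries an acetyl group at C1 (trans to the C7a–C7 bond) and, cis to it, an angelate at C2. The six ring stereocentres C2, C1, C7a, C7, C6 and C3a are contiguous, and the epoxy ester adds two more that must come in as a single enantiomer. Fragile elements are the β-acyloxy ketone (E1cB loss of the C2 ester, retro-aldol at the hydroxy stage), the enolisable C1, the Z-configured 2-methylbut-2-enoate, the glycidic ester and the acid-sensitive 1,1-disubstituted alkene. The real difficulty is the trans ring fusion combined with the contiguous stereo array and two different esters on two hindered secondary carbinols, one of them next to an epimerisable and eliminable centre. The key step exploits the pattern CH3–C(=O)–C1–C2–O: the acetyl carbon is read as a former ring carbon, so ring B with its C1–C2 bond is the contraction product of a 2-methyl-2,3-epoxy ketone in a trans-decalin whose ring A is already that of the target.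

## Logic of the disconnections

22 ⇒ 17 + 20. The acyl C–O bond at C6 is cut first because the glycidic ester is the most acid-labile part and should be attached last. This removes two stereocentres and the epoxide and makes the route convergent. The forward step must acylate an axial alcohol flanked by the isopropyl group with an α-quaternary acid, mildly enough for the β-acyloxy ketone.

20 ⇒ 19 ⇒ 18 ⇒ 14. The carboxyl oxidation level, then the two epoxide C–O bonds, then the carbinol oxidation level are removed. An allylic alcohol allows reagent-controlled epoxidation, and both esters of 22 then derive from 14. The forward steps must keep the Z geometry and select one face of a Z-trisubstituted allylic alcohol.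

17 ⇒ 16 ⇒ 13 + 14. The O–Si bond at C6 and the acyl C–O bond at C2 are cut. The silyl ether is what allows the two secondary alcohols to receive two different acids in turn. The forward steps need an esterification that neither isomerises the Z acid nor opens the β-hydroxy ketone, and a desilylation without base.

13 ⇒ 12. The C2–H bond is cut, and C1 goes with it because C1 in 12 lies between two carbonyls and is stereolabile. Two stereocentres disappear. The forward step must distinguish the ring carbonyl from the acetyl carbonyl and deliver hydride to one face of one C1 epimer while C1 equilibrates.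

12 ⇒ 11. The C1–C2 bond of ring B is cut and the carbonyl carbon is returned to the methyl-bearing carbon. The acetylcyclopentanone becomes a six-membered epoxy ketone, so the trans-hydrindane problem becomes a trans-decalin problem with the enone pattern of a commodity terpenoid ketone. The forward step needs acyl migration in preference to methyl or hydride migration, and must tolerate the alkene and the silyl ether.

11 ⇒ 10 ⇒ 9. The epoxide C–O bonds and the O–Si bond are cut. This returns a plain enone and a free alcohol. The forward steps need an epoxidation that touches only the electron-poor alkene and a silylation of a hindered axial alcohol.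

9 ⇒ 8. The C5–C6 bond of ring A is cut as a retro-ene. Ring A, the C6 stereocentre and the methylene vanish and an aldehyde faces an isopropenyl group already present in 5. The forward step needs a chair transition state that delivers the axial alcohol on a trans-fused ring.

8 ⇒ 7 ⇒ 6 + 4. The aldehyde is traced to a primary nitro group, then the C7–C7a bond is cut. The nitroalkene supplies C6 and C7 with the isopropyl group and an umpoled aldehyde carbon. The forward step needs γ- rather than α-attack of the dienol ether, approach anti to the isopropenyl group and control of the side-chain centre.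

6 ⇒ 5, and 4 ⇒ 1 + 2 through 3. The O–Si bond and the nitroalkene C=C bond are cut. Everything is then commercial. The forward steps need enolisation of 5 toward C4 and not C6, and an E-selective dehydration.

## Other disconnections considered

Alternative 1: The cut is through C7–C7a and C3a–C7a of the cadinane, tracing the whole decalin to acyclic (2E,6E)-farnesyl diphosphate A1. In the forward sense a γ-cadinene synthase would ionise A1, close the ten-membered ring, then the second six-membered ring, and release γ-cadinene A2 with the C4 methylene.
- In its favour: one operation from a fermentable precursor would give both six-membered rings, the carbon stereocentres C3a, C7 and C7a and the methylene. On step economy to the carbon skeleton and on stereocontrol of those three centres it is better than the five steps that lead to 9.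
- Against it here: A2 carries no oxygen. Allylic oxidation of ring B could plausibly reach the enone of 10, but the axial C6 hydroxyl lies on an unactivated methylene beside the isopropyl group and competes with several allylic sites, so a second, hydroxylating enzyme would be needed. A synthase of the right enantiomeric series must also be available.
- Comparison: A2 is 10 without its two oxygens, whereas the chosen plan builds ring A around the C6 oxygen. The cationic cascade is more direct than the polar bond constructions used here, but it ends at the cadinane, so the epoxidation and acyl-shift contraction would still be required. Overall step economy is better to the skeleton and open-ended for the oxidation pattern.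

Alternative 2: The cut is through C4–C5 and C3a–C7a. In the forward sense the allene–diene A3 would undergo a thermal intramolecular Diels–Alder reaction, the inner allene double bond adding to the 2-silyloxy diene C5=C6–C7=C7a across a three-atom tether, to give the hydrindane A4.
- In its favour: both rings, C3a, C7a and the methylene would form in one step, no rearrangement is needed, and the C1 acetyl (as ketal) and the C2 oxygen are carried in. On skeleton built per step and on predictability of constitution it is the equal or the better of the chosen plan.
- Against it here: trans fusion in cycloadditions of this tether length is seldom well controlled, and only the two tether stereocentres would steer it. The outer allene double bond may compete. A3 needs an acyclic stereodiad, a geometrically defined trisubstituted diene with a labile silyl enol ether and a terminal allene.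
- Comparison: after the cycloaddition C7 (protonation of the enol ether) and the axial C6 alcohol would still have to be set on a ring with an epimerisable centre, whereas the chosen plan sets them in bond-forming steps on rigid rings. Once the synthesis of A3 is counted, step economy is comparable at best, and the chosen plan is stronger on relative configuration.

Alternative 3: The cut is through C5–C6 of ring A on an already contracted ring B. In the forward sense Me2AlCl would promote the carbonyl–ene reaction of keto aldehyde A7 to give A8. A7 would be assembled from (R)-limonene A5 and isovaleraldehyde A6, the latter supplying C6, C7 and the isopropyl group by conjugate addition to an oxidised, ring-contracted derivative of A5. The (R)-enantiomer is assumed on the basis that the ring is contracted by an oxidative 1,2-shift that extrudes the methyl-bearing alkene carbon as the acetyl group.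
- In its favour: the ene closure is the same as step 5 and A8 is the desilylated form of 12, so on these points it is equal. No Lewis acid rearrangement is run on an advanced bicyclic intermediate. C7 could be set under amine-catalyst control, which is better than the substrate control of step 3, and A5 is cheaper than 5.
- Against it here: the C2 oxygen is absent from A5 and must be introduced, passing through a doubly activated cyclopentenone acceptor prone to self-condensation. The oxidative contraction must choose between the two alkenes of A5. Trans selectivity relative to the isopropenyl group is less secure on a cyclopentene than on the cyclohexadiene 6. The ene reaction would have to run on an acidic, chelating 1,3-diketone that ties up the aluminium reagent.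
- Comparison: 5 already holds the ring methyl, the C2 carbonyl and the C3a centre in one six-membered ring, where the trans relationship and the later contraction are easier to control. Step counts should be similar, and the mechanistic risk is shifted from the rearrangement to the oxidation and conjugate-addition stages.

Key step: step 8

## Route

Step 1
Reactants: 1 isobutyraldehyde (2-methylpropanal); 2 nitromethane
Product: 4 (E)-3-methyl-1-nitrobut-1-ene, via 3-methyl-1-nitrobutan-2-ol 3 (not isolated)
Conditions: MeNO2 (3 equiv), KOt-Bu (5 mol %), THF/t-BuOH, 0 °C; AcOH (5 mol %), concentrate; then MsCl, Et3N, CH2Cl2, 0 °C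
Reagents that add atoms: none
Why: Henry (nitroaldol) addition, then mesylation and E1cB elimination; the conjugated nitroalkene should form as the E isomer under thermodynamic control.

Step 2
Reactants: 5 (S)-carvone
Product: 6 trimethyl{[(5R)-2-methyl-5-(prop-1-en-2-yl)cyclohexa-1,3-dien-1-yl]oxy}silane (linear dienol ether)
Conditions: i-Pr2NMgBr (from EtMgBr and i-Pr2NH), TMSCl, Et3N, DMPU, Et2O, 0 → 25 °C
Reagents that add atoms: chlorotrimethylsilane, C[Si](C)(C)Cl
Why: Thermodynamic silyl enol ether formation with a bromomagnesium amide: the magnesium enolates equilibrate by proton transfer faster than they are silylated, so the kinetic C6 enolate should funnel into the conjugated C1=C2–C3=C4 dienolate, which is trapped on oxygen; C5 is not part of the dienolate and keeps its configuration.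

Step 3
Reactants: 6 linear dienol ether; 4 (E)-3-methyl-1-nitrobut-1-ene
Product: 7 (4R,5R)-2-methyl-4-[(2S)-3-methyl-1-nitrobutan-2-yl]-5-(prop-1-en-2-yl)cyclohex-2-en-1-one
Conditions: SnCl4 (1.0 equiv), CH2Cl2, −78 °C; then aq. NaHCO3, 0 °C
Reagents that add atoms: none
Why: Vinylogous Mukaiyama–Michael addition to a nitroalkene: the dienol ether should react at its γ-carbon C4 (the α-carbon is fully substituted) on the face anti to the C5 isopropenyl group (4,5-trans); the side-chain centre is expected from a compact, cycloaddition-like approach with the nitro group over the diene and the isopropyl group outside, and mild hydrolysis of the nitronate returns the enone.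

Step 4
Reactants: 7 nitro enone
Product: 8 (2S)-3-methyl-2-[(1R,6R)-3-methyl-4-oxo-6-(prop-1-en-2-yl)cyclohex-2-en-1-yl]butanal
Conditions: NaOMe (1.05 equiv), MeOH, 0 °C; then aq. TiCl3, NH4OAc (pH 5–6), 0 → 25 °C
Reagents that add atoms: water, O
Why: Reductive Nef reaction: the nitronate is reduced by TiCl3 to the imine, which hydrolyses in the buffered medium, so neither the enone nor the α-branched aldehyde centre meets strong acid or base.

Step 5
Reactants: 8 keto aldehyde
Product: 9 (4aR,5S,6R,8aR)-6-hydroxy-3-methyl-8-methylidene-5-(propan-2-yl)-4a,5,6,7,8,8a-hexahydronaphthalen-2(1H)-one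
Conditions: Me2AlCl (2.2 equiv), CH2Cl2, −78 → −20 °C
Reagents that add atoms: none
Why: Type 2 intramolecular carbonyl–ene reaction (tether on the central carbon of the isopropenyl ene unit): the aldehyde carbon bonds to the terminal CH2, a methyl hydrogen passes to oxygen and the alkene ends exocyclic; in the chair transition state with equatorial isopropyl the complexed C=O must be axial to reach that hydrogen, which should give the axial C6 alcohol cis to the isopropyl group on a trans-fused decalin.

Step 6
Reactants: 9 hydroxy enone
Product: 10 (4aR,5S,6R,8aR)-6-[(tert-butyldimethylsilyl)oxy]-3-methyl-8-methylidene-5-(propan-2-yl)-4a,5,6,7,8,8a-hexahydronaphthalen-2(1H)-one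
Conditions: TBSOTf, 2,6-lutidine, CH2Cl2, −78 → 0 °C
Reagents that add atoms: tert-butyldimethylsilyl trifluoromethanesulfonate, CC(C)(C)[Si](C)(C)OS(=O)(=O)C(F)(F)F
Why: Silylation of a hindered axial secondary alcohol calls for the silyl triflate; 2,6-lutidine is too weak a base to enolise the enone.

Step 7
Reactants: 10 silyl ether enone
Product: 11 (3S,4S,4aR,5S,6R,8aR)-6-[(tert-butyldimethylsilyl)oxy]-3,4-epoxy-3-methyl-8-methylidene-5-(propan-2-yl)-3,4,4a,5,6,7,8,8a-octahydronaphthalen-2(1H)-one (α-epoxide)
Conditions: 30% aq. H2O2, NaOH (0.3 equiv), MeOH, 0 °C
Reagents that add atoms: hydrogen peroxide, OO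
Why: Weitz–Scheffer epoxidation: hydroperoxide adds only to the electron-poor enone and leaves the 1,1-disubstituted alkene; axial attack at C4 on the α face should give the α-epoxide, and this configuration is erased in step 8 in any case.

Step 8
Reactants: 11 epoxy ketone
Product: 12 1-[(3aR,6R,7S,7aR)-6-[(tert-butyldimethylsilyl)oxy]-2-hydroxy-4-methylidene-7-(propan-2-yl)-3a,4,5,6,7,7a-hexahydro-3H-inden-1-yl]ethan-1-one (enol form of the 1-acetyl-2-oxo trans-hydrindane)
Conditions: BF3·OEt2 (0.5 equiv), CH2Cl2, −40 → 0 °C
Reagents that add atoms: none
Why: BF3 coordinates the epoxide oxygen and the C4–O bond (to the carbon β to the carbonyl, the later C1) lengthens, because cleavage of the C3–O bond would place positive charge next to the carbonyl carbon. As this bond breaks, the carbonyl carbon C2 migrates from the methyl-bearing C3 to C4 on the face opposite the departing oxygen, and the oxygen left on C3 becomes the acetyl carbonyl. The closest known reaction type is the Lewis-acid rearrangement of 2,3-epoxycyclohexanones to 2-acylcyclopentanones by 1,2-acyl shift. Ring B is therefore closed by ring contraction through a 1,2-shift and not by an exo or endo cyclisation. No stereocentre is created: the new sp3 centre C1 lies between two carbonyls and is lost in the enol, while C3a, C6, C7 and C7a are untouched and the trans fusion is carried over. The selectivity needed is β C–O cleavage with acyl migration over methyl migration or hydride shift, which would give a 1,2-dione or a cyclohexane-1,3-dione; the carbonyl group secures it by disfavouring ionisation at C3, together with the high migratory aptitude of acyl. Sub-stoichiometric BF3·OEt2 at low temperature is chosen to spare the exocyclic alkene and the silyl ether, whose oxygen cannot bridge to the cationic carbon because the C4a–C4 bond is equatorial on ring A.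

Step 9
Reactants: 12 enolised diketone
Product: 13 1-[(1R,2S,3aR,6R,7S,7aR)-6-[(tert-butyldimethylsilyl)oxy]-2-hydroxy-4-methylidene-7-(propan-2-yl)octahydro-1H-inden-1-yl]ethan-1-one
Conditions: ketoreductase (NADPH-dependent, selected from a panel), NADP+ (cat.), i-PrOH (10% v/v), DMSO (10% v/v), phosphate buffer pH 7.0, 30 °C
Reagents that add atoms: none
Why: Ketoreductase-catalysed dynamic reductive kinetic resolution of an α-substituted 1,3-diketone: C1 epimerises through the enol faster than hydride is delivered, and the enzyme is selected to reduce the ring carbonyl C2 from the α face of the 1β-acetyl epimer; this matches the substrate bias (acetyl trans to the C7a–C7 bond, hydride anti to the acetyl group) and should give the cis-β-hydroxy ketone.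

Step 10
Reactants: 13 β-hydroxy ketone; 14 angelic acid [(2Z)-2-methylbut-2-enoic acid]
Product: 16 (1R,2S,3aR,6R,7S,7aR)-1-acetyl-6-[(tert-butyldimethylsilyl)oxy]-4-methylidene-7-(propan-2-yl)octahydro-1H-inden-2-yl (2Z)-2-methylbut-2-enoate, via angeloyl mixed anhydride 15 (not isolated)
Conditions: 14, 2,4,6-trichlorobenzoyl chloride, Et3N (1.0 equiv), toluene, 25 °C; then 13, toluene, 60 °C
Reagents that add atoms: none
Why: Yamaguchi-type esterification run without a nucleophilic catalyst: the alcohol attacks the less hindered angeloyl carbonyl, and since no acylpyridinium forms the Z alkene should not drift to the E isomer; the near-neutral medium protects the β-hydroxy ketone from retro-aldol cleavage and the product from elimination.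

Step 11
Reactants: 16 silyl ether angelate
Product: 17 (1R,2S,3aR,6R,7S,7aR)-1-acetyl-6-hydroxy-4-methylidene-7-(propan-2-yl)octahydro-1H-inden-2-yl (2Z)-2-methylbut-2-enoate
Conditions: HF·pyridine, pyridine, THF, 0 → 25 °C
Reagents that add atoms: none
Why: Acidic fluoride desilylation; buffered HF·pyridine avoids the basic fluoride conditions that would eliminate the β-acyloxy ketone and leaves the ester and the exocyclic alkene alone.

Step 12
Reactants: 14 angelic acid
Product: 18 (2Z)-2-methylbut-2-en-1-ol
Conditions: LiAlH4, Et2O, 0 °C
Reagents that add atoms: none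
Why: Hydride reduction of the carboxylic acid to the allylic alcohol; 1,2-reduction at low temperature should keep the Z geometry.

Step 13
Reactants: 18 (2Z)-2-methylbut-2-en-1-ol
Product: 19 [(2R,3S)-2,3-dimethyloxiran-2-yl]methanol
Conditions: Ti(Oi-Pr)4 (10 mol %), D-(−)-diisopropyl tartrate (12 mol %), t-BuOOH, 4 Å molecular sieves, CH2Cl2, −20 °C
Reagents that add atoms: tert-butyl hydroperoxide, CC(C)(C)OO
Why: Sharpless asymmetric epoxidation; the D-(−)-tartrate should deliver oxygen to the face that makes C2 R, and syn addition to the Z alkene then fixes C3 as S (trans-2,3-dimethyl epoxide).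

Step 14
Reactants: 19 epoxy alcohol
Product: 20 (2S,3S)-2,3-dimethyloxirane-2-carboxylic acid
Conditions: RuCl3·xH2O (2 mol %), NaIO4, MeCN/EtOAc/H2O, 0 → 25 °C
Reagents that add atoms: sodium periodate, [Na+].[O-]I(=O)(=O)=O; water, O
Why: Oxidation of a primary epoxy alcohol to the glycidic acid by RuO4 generated catalytically from RuCl3 and NaIO4; no stereocentre is touched, and the C2 descriptor changes from R to S only because the carboxyl group now outranks C3.

Step 15
Reactants: 17 C6 alcohol; 20 epoxy acid
Product: 22 (1R,2S,3aR,6R,7S,7aR)-1-acetyl-4-methylidene-2-{[(2Z)-2-methylbut-2-enoyl]oxy}-7-(propan-2-yl)octahydro-1H-inden-6-yl (2S,3S)-2,3-dimethyloxirane-2-carboxylate, via epoxy acid mixed anhydride 21 (not isolated)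
Conditions: 20, 2,4,6-trichlorobenzoyl chloride, Et3N, toluene, 25 °C; then 17, DMAP (1.5 equiv), toluene, 25 → 40 °C
Reagents that add atoms: none
Why: Yamaguchi esterification, the standard answer to a hindered secondary alcohol and an α-quaternary acid; the acyl donor has no isomerisable alkene, all stereocentres are already in place, and the mild temperature should limit E1cB loss of the C2 angelate.

## Compound list

1 | isobutyraldehyde (2-methylpropanal) | CC(C)C=O | starting material
2 | nitromethane | C[N+](=O)[O-] | starting material
3 | 3-methyl-1-nitrobutan-2-ol (racemic) | CC(C)C(O)C[N+](=O)[O-] | intermediate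
4 | (E)-3-methyl-1-nitrobut-1-ene | CC(C)/C=C/[N+](=O)[O-] | intermediate
5 | (S)-carvone | CC1=CC[C@@H](CC1=O)C(C)=C | starting material
6 | trimethyl{[(5R)-2-methyl-5-(prop-1-en-2-yl)cyclohexa-1,3-dien-1-yl]oxy}silane | CC1=C(O[Si](C)(C)C)C[C@H](C=C1)C(C)=C | intermediate
7 | (4R,5R)-2-methyl-4-[(2S)-3-methyl-1-nitrobutan-2-yl]-5-(prop-1-en-2-yl)cyclohex-2-en-1-one | [O-][N+](=O)C[C@@H](C(C)C)[C@@H]1C=C(C)C(=O)C[C@H]1C(C)=C | intermediate
8 | (2S)-3-methyl-2-[(1R,6R)-3-methyl-4-oxo-6-(prop-1-en-2-yl)cyclohex-2-en-1-yl]butanal | O=C[C@@H](C(C)C)[C@@H]1C=C(C)C(=O)C[C@H]1C(C)=C | intermediate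
9 | (4aR,5S,6R,8aR)-6-hydroxy-3-methyl-8-methylidene-5-(propan-2-yl)-4a,5,6,7,8,8a-hexahydronaphthalen-2(1H)-one | C=C1C[C@@H](O)[C@@H](C(C)C)[C@@H]2C=C(C)C(=O)C[C@@H]12 | intermediate
10 | (4aR,5S,6R,8aR)-6-[(tert-butyldimethylsilyl)oxy]-3-methyl-8-methylidene-5-(propan-2-yl)-4a,5,6,7,8,8a-hexahydronaphthalen-2(1H)-one | C=C1C[C@@H](O[Si](C)(C)C(C)(C)C)[C@@H](C(C)C)[C@@H]2C=C(C)C(=O)C[C@@H]12 | intermediate
11 | (3S,4S,4aR,5S,6R,8aR)-6-[(tert-butyldimethylsilyl)oxy]-3,4-epoxy-3-methyl-8-methylidene-5-(propan-2-yl)-3,4,4a,5,6,7,8,8a-octahydronaphthalen-2(1H)-one | C=C1C[C@@H](O[Si](C)(C)C(C)(C)C)[C@@H](C(C)C)[C@@H]2[C@@H]3O[C@]3(C)C(=O)C[C@@H]12 | intermediate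
12 | 1-[(3aR,6R,7S,7aR)-6-[(tert-butyldimethylsilyl)oxy]-2-hydroxy-4-methylidene-7-(propan-2-yl)-3a,4,5,6,7,7a-hexahydro-3H-inden-1-yl]ethan-1-one (enol tautomer) | C=C1C[C@@H](O[Si](C)(C)C(C)(C)C)[C@@H](C(C)C)[C@@H]2C(C(C)=O)=C(O)C[C@@H]12 | intermediate
13 | 1-[(1R,2S,3aR,6R,7S,7aR)-6-[(tert-butyldimethylsilyl)oxy]-2-hydroxy-4-methylidene-7-(propan-2-yl)octahydro-1H-inden-1-yl]ethan-1-one | C=C1C[C@@H](O[Si](C)(C)C(C)(C)C)[C@@H](C(C)C)[C@@H]2[C@@H](C(C)=O)[C@@H](O)C[C@@H]12 | intermediate
14 | angelic acid, (2Z)-2-methylbut-2-enoic acid | C/C=C(/C)C(=O)O | starting material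
15 | (2Z)-2-methylbut-2-enoic 2,4,6-trichlorobenzoic anhydride | C/C=C(/C)C(=O)OC(=O)c1c(Cl)cc(Cl)cc1Cl | intermediate
16 | (1R,2S,3aR,6R,7S,7aR)-1-acetyl-6-[(tert-butyldimethylsilyl)oxy]-4-methylidene-7-(propan-2-yl)octahydro-1H-inden-2-yl (2Z)-2-methylbut-2-enoate | C=C1C[C@@H](O[Si](C)(C)C(C)(C)C)[C@@H](C(C)C)[C@@H]2[C@@H](C(C)=O)[C@@H](OC(=O)/C(C)=C\C)C[C@@H]12 | intermediate
17 | (1R,2S,3aR,6R,7S,7aR)-1-acetyl-6-hydroxy-4-methylidene-7-(propan-2-yl)octahydro-1H-inden-2-yl (2Z)-2-methylbut-2-enoate | C=C1C[C@@H](O)[C@@H](C(C)C)[C@@H]2[C@@H](C(C)=O)[C@@H](OC(=O)/C(C)=C\C)C[C@@H]12 | intermediate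
18 | (2Z)-2-methylbut-2-en-1-ol | C/C=C(/C)CO | intermediate
19 | [(2R,3S)-2,3-dimethyloxiran-2-yl]methanol | OC[C@@]1(C)O[C@H]1C | intermediate
20 | (2S,3S)-2,3-dimethyloxirane-2-carboxylic acid | OC(=O)[C@@]1(C)O[C@H]1C | intermediate
21 | (2S,3S)-2,3-dimethyloxirane-2-carboxylic 2,4,6-trichlorobenzoic anhydride | O=C(OC(=O)c1c(Cl)cc(Cl)cc1Cl)[C@@]1(C)O[C@H]1C | intermediate
22 | (1R,2S,3aR,6R,7S,7aR)-1-acetyl-4-methylidene-2-{[(2Z)-2-methylbut-2-enoyl]oxy}-7-(propan-2-yl)octahydro-1H-inden-6-yl (2S,3S)-2,3-dimethyloxirane-2-carboxylate | C=C1C[C@@H](OC(=O)[C@@]2(C)O[C@H]2C)[C@@H](C(C)C)[C@@H]2[C@@H](C(C)=O)[C@@H](OC(=O)/C(C)=C\C)C[C@@H]12 | target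

## Step count and least certain steps

Total step count: 15. Longest linear sequence: 11 steps (from 5 through steps 2–11 and 15; equally from 1 through steps 1, 3–11 and 15).

Step 8 (key step). Most likely to go wrong: methyl migration or hydride shift competing with the acyl shift once the β C–O bond opens, because the migration terminus is secondary and the trans-decalin restricts alignment of the ring bond; acid-induced migration of the exocyclic double bond or loss of the silyl group are further risks. Fallback: the rearrangement would be tried on the diastereomeric epoxide, in which the acyl carbon approaches from the other face. Setting out from 10, Luche reduction (NaBH4, CeCl3·7H2O, MeOH, −78 °C) should give the β allylic alcohol F3. Hydroxyl-directed epoxidation (VO(acac)2, t-BuOOH, CH2Cl2) should give the syn epoxy alcohol F4. Dess–Martin oxidation would give the β-epoxy ketone F5, which under the conditions of step 8 comes back to the route at 12.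

Step 2. Most likely to go wrong: enolisation toward C6 with incomplete equilibration, giving the cross-conjugated dienol ether, since C6 is the kinetic site. Fallback: setting out from 5, kinetic enolisation (LDA, THF, −78 °C; TMSCl) would deliberately give the cross-conjugated dienol ether F1. F1 would then be equilibrated by reversible C-protonation with a catalytic amount of a silyl triflate–amine triflate pair in CH2Cl2 to the conjugated isomer, returning to the route at 6.

Step 3. Most likely to go wrong: poor diastereoface selection at the side-chain carbon if open and compact transition states compete, since this centre is set outside the ring. Fallback: the bond would be made by a concerted cycloaddition so that the endo rule sets the centre. Setting out from 6 and 4, heating in toluene (90 °C) should give the endo-nitro bicyclo[2.2.2]octene adduct F2. Desilylation (TBAF, AcOH, THF, 0 °C) would trigger retro-Henry opening of the bridgehead β-nitro alkoxide and return to the route at 7.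

Step 9. Most likely to go wrong: reduction of the acetyl carbonyl instead of the ring carbonyl, because methyl ketones are intrinsically good ketoreductase substrates, or slow turnover of a lipophilic substrate. Fallback: setting out from 12, ruthenium-catalysed asymmetric transfer hydrogenation with dynamic kinetic resolution (RuCl[(S,S)-TsDPEN](p-cymene) or its enantiomer, HCO2H/Et3N, CH2Cl2, 25 °C) would be used, with the ligand enantiomer matched to the substrate bias; it returns to the route at 13 and needs no new compound.

Step 15. Most likely to go wrong: slow acylation of the axial, isopropyl-flanked alcohol, which leaves time for base-induced elimination of the C2 ester and for acyl transfer from the wrong carbonyl of the mixed anhydride. Fallback: the order of the two esterifications would be inverted so that the hindered one is done on a robust substrate. Setting out from 12, HF·pyridine would give the hydroxy diketone F6 (the same structure as A8). Excess 21 with DMAP, followed by methanolic NaHCO3 to cleave any enol ester, would give the C6 epoxy ester diketone F7. Ketoreductase reduction as in step 9 would give the hydroxy ketone F8, and angeloylation with 15 as in step 10 would return to the route at 22.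

## Further compounds

F1 | step 2 | trimethyl{[(3S)-6-methyl-3-(prop-1-en-2-yl)cyclohexa-1,5-dien-1-yl]oxy}silane | CC1=CC[C@H](C(C)=C)C=C1O[Si](C)(C)C
F2 | step 3 | trimethyl{[2-methyl-6-nitro-5-(propan-2-yl)-8-(prop-1-en-2-yl)bicyclo[2.2.2]oct-2-en-1-yl]oxy}silane, nitro group endo | C[Si](C)(C)O[C@@]12C[C@@H](C(C)=C)[C@@H](C=C1C)[C@H](C(C)C)[C@H]2[N+](=O)[O-]
F3 | step 8 | 2β-allylic alcohol from 10: 6-[(tert-butyldimethylsilyl)oxy]-3-methyl-8-methylidene-5-(propan-2-yl)-1,2,4a,5,6,7,8,8a-octahydronaphthalen-2-ol | C=C1C[C@@H](O[Si](C)(C)C(C)(C)C)[C@@H](C(C)C)[C@@H]2C=C(C)[C@@H](O)C[C@@H]12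
F4 | step 8 | 3β,4β-epoxy-2β-alcohol: 6-[(tert-butyldimethylsilyl)oxy]-3,4-epoxy-3-methyl-8-methylidene-5-(propan-2-yl)decahydronaphthalen-2-ol | C=C1C[C@@H](O[Si](C)(C)C(C)(C)C)[C@@H](C(C)C)[C@@H]2[C@H]3O[C@@]3(C)[C@@H](O)C[C@@H]12
F5 | step 8 | β-epoxy ketone, the 3,4-diastereomer of 11 | C=C1C[C@@H](O[Si](C)(C)C(C)(C)C)[C@@H](C(C)C)[C@@H]2[C@H]3O[C@@]3(C)C(=O)C[C@@H]12
F0 | step 9 | none | none
F6 | step 15 | 1-[(3aR,6R,7S,7aR)-2,6-dihydroxy-4-methylidene-7-(propan-2-yl)-3a,4,5,6,7,7a-hexahydro-3H-inden-1-yl]ethan-1-one (enol tautomer) | C=C1C[C@@H](O)[C@@H](C(C)C)[C@@H]2C(C(C)=O)=C(O)C[C@@H]12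
F7 | step 15 | (3aR,5R,4S,7aR)-3-acetyl-2-hydroxy-7-methylidene-4-(propan-2-yl)-3a,4,5,6,7,7a-hexahydro-1H-inden-5-yl (2S,3S)-2,3-dimethyloxirane-2-carboxylate (enol tautomer; C6 epoxy ester of F6) | C=C1C[C@@H](OC(=O)[C@@]3(C)O[C@H]3C)[C@@H](C(C)C)[C@@H]2C(C(C)=O)=C(O)C[C@@H]12
F8 | step 15 | (1R,2S,3aR,6R,7S,7aR)-1-acetyl-2-hydroxy-4-methylidene-7-(propan-2-yl)octahydro-1H-inden-6-yl (2S,3S)-2,3-dimethyloxirane-2-carboxylate | C=C1C[C@@H](OC(=O)[C@@]3(C)O[C@H]3C)[C@@H](C(C)C)[C@@H]2[C@@H](C(C)=O)[C@@H](O)C[C@@H]12
A1 | alternative 1 | (2E,6E)-farnesyl diphosphate | CC(C)=CCC/C(C)=C/CC/C(C)=C/COP(=O)(O)OP(=O)(O)O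
A2 | alternative 1 | γ-cadinene (enantiomer matching 10) | C=C1CC[C@@H](C(C)C)[C@@H]2C=C(C)CC[C@@H]12
A3 | alternative 2 | acyclic allene–diene: terminal allene C3a=C4=CH2, tether C3, C2 (OTBS), C1 (2-methyl-1,3-dioxolan-2-yl), diene C7a=C7(i-Pr)–C6(OSiEt3)=C5 | C=C=CC[C@H](O[Si](C)(C)C(C)(C)C)[C@H](C1(C)OCCO1)/C=C(/C(=C)O[Si](CC)(CC)CC)C(C)C
A4 | alternative 2 | trans-hydrindane with C4 methylene, C6 triethylsilyl enol ether, C1 dioxolane, C2 OTBS | C=C1CC(O[Si](CC)(CC)CC)=C(C(C)C)[C@@H]2[C@@H](C3(C)OCCO3)[C@@H](O[Si](C)(C)C(C)(C)C)C[C@@H]12
A5 | alternative 3 | (R)-limonene | CC1=CC[C@@H](CC1)C(C)=C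
A6 | alternative 3 | isovaleraldehyde (3-methylbutanal) | CC(C)CC=O
A7 | alternative 3 | (2S)-2-[(1R,5R)-2-acetyl-3-hydroxy-5-(prop-1-en-2-yl)cyclopent-2-en-1-yl]-3-methylbutanal (enol tautomer) | O=C[C@@H](C(C)C)[C@@H]1C(C(C)=O)=C(O)C[C@H]1C(C)=C
A8 | alternative 3 | 1-[(3aR,6R,7S,7aR)-2,6-dihydroxy-4-methylidene-7-(propan-2-yl)-3a,4,5,6,7,7a-hexahydro-3H-inden-1-yl]ethan-1-one (enol tautomer) | C=C1C[C@@H](O)[C@@H](C(C)C)[C@@H]2C(C(C)=O)=C(O)C[C@@H]12
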